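**Plan**
- Retrosynthetic cuts, in order: the 5-O–CH3 and 2'-O–benzyl bonds (final unmasking), the O1–C8a bond of the pyranone, the bond between the diketone methine (future C3) and the ring-B carbonyl carbon (future C2), and the aryl–C4 bond to 1,2,3,4-tetramethoxybenzene.
- Forward: ring A is made fully methoxylated from 2,3,4-trimethoxybenzaldehyde, then ortho-lithiation and Weinreb acylation attach C4–C3(OMe). Enolate aroylation then joins ring B through C2, and ring C is closed last by anodic C–H/O–H coupling.
- Enabling feature: in the 2,3,4,5-tetramethoxyphenyl ketone the only ring hydrogen sits on the carbon that becomes C8a, ortho to the acyl-bearing C4a and next to the future C8 methoxyl. O1 can therefore be joined to ring A without an ortho phenol or a halide.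
- Stereochemistry: the target has none. The one stereocentre on the way (the methine of diketone 15) is racemic and becomes sp2 on ring closure.

Key step: step 8

Remark: the target has no stereocentre and no stereogenic double bond, so "single enantiomer" is read as the one constitution drawn and no asymmetric step is needed.

**Step 1**
Reactants: 1 2,3,4-trimethoxybenzaldehyde
Product: 3 2,3,4-trimethoxyphenol, via 2,3,4-trimethoxyphenyl formate 2 (not isolated)
Conditions: 30% aq. H2O2, cat. H2SO4, MeOH, rt
Reagents that add atoms: hydrogen peroxide, OO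
Why: Acid-catalysed Dakin oxidation, in which the ortho/para-methoxylated aryl group should migrate in preference to hydride (Baeyer–Villiger type) and the formate is methanolysed in the same pot.

**Step 2**
Reactants: 3 2,3,4-trimethoxyphenol
Product: 4 1,2,3,4-tetramethoxybenzene
Conditions: MeI, K2CO3, acetone, reflux
Reagents that add atoms: iodomethane, CI
Why: Williamson O-methylation of the phenoxide, a routine SN2 reaction that leaves the three existing methyl ethers untouched.

**Step 3**
Reactants: 5 methoxyacetyl chloride; 6 N,O-dimethylhydroxylamine hydrochloride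
Product: 7 N,2-dimethoxy-N-methylacetamide
Conditions: Et3N (2.2 equiv), CH2Cl2, 0 °C to rt
Reagents that add atoms: none
Why: Schotten–Baumann-type N-acylation of the liberated hydroxylamine by the acid chloride, the standard preparation of a Weinreb amide.

**Step 4**
Reactants: 4 1,2,3,4-tetramethoxybenzene; 7 N,2-dimethoxy-N-methylacetamide
Product: 9 2-methoxy-1-(2,3,4,5-tetramethoxyphenyl)ethan-1-one, via (2,3,4,5-tetramethoxyphenyl)lithium 8 (not isolated)
Conditions: n-BuLi, TMEDA, THF, 0 °C; then 7, −78 °C to 0 °C; aq. NH4Cl
Reagents that add atoms: none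
Why: Directed ortho-metalation next to a methoxy group (the two free positions of 4 are equivalent) followed by the Weinreb ketone synthesis, in which the amide guards against double addition.

**Step 5**
Reactants: 10 2-hydroxy-4-methoxybenzoic acid
Product: 12 2-(benzyloxy)-4-methoxybenzoic acid, via benzyl 2-(benzyloxy)-4-methoxybenzoate 11 (not isolated)
Conditions: BnBr (2.2 equiv), K2CO3, DMF, 60 °C; then NaOH, MeOH/H2O, 60 °C; aq. HCl
Reagents that add atoms: benzyl bromide, BrCc1ccccc1
Why: Williamson benzylation of both the phenol and the carboxylate followed by saponification of the benzyl ester, under which the aryl benzyl ether is inert.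

**Step 6**
Reactants: 12 2-(benzyloxy)-4-methoxybenzoic acid
Product: 13 2-(benzyloxy)-4-methoxybenzoyl chloride
Conditions: (COCl)2, cat. DMF, CH2Cl2, 0 °C to rt; evaporate, use crude
Reagents that add atoms: oxalyl chloride, O=C(Cl)C(=O)Cl
Why: Acid chloride formation with oxalyl chloride under Vilsmeier-type DMF catalysis, mild enough for the benzyl ether and the electron-rich ring.

**Step 7**
Reactants: 9 2-methoxy-1-(2,3,4,5-tetramethoxyphenyl)ethan-1-one; 13 2-(benzyloxy)-4-methoxybenzoyl chloride
Product: 15 1-[2-(benzyloxy)-4-methoxyphenyl]-2-methoxy-3-(2,3,4,5-tetramethoxyphenyl)propane-1,3-dione (racemic), via lithium 2-methoxy-1-(2,3,4,5-tetramethoxyphenyl)ethen-1-olate 14 (not isolated)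
Conditions: LiHMDS (2.2 equiv), THF, −78 °C; then 13, −78 °C to 0 °C; aq. NH4Cl
Reagents that add atoms: none
Why: Claisen-type C-acylation of a preformed lithium enolate by an aroyl chloride, in which the second equivalent of base converts the more acidic diketone into its enolate and so blocks a second acylation.

**Step 8**
Reactants: 15 1-[2-(benzyloxy)-4-methoxyphenyl]-2-methoxy-3-(2,3,4,5-tetramethoxyphenyl)propane-1,3-dione
Product: 16 2'-benzyloxy-3,5,6,7,8,4'-hexamethoxyflavone, i.e. 2-[2-(benzyloxy)-4-methoxyphenyl]-3,5,6,7,8-pentamethoxy-4H-chromen-4-one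
Conditions: graphite anode, Pt cathode, undivided cell, constant current, ca. 2.2 F/mol, n-Bu4NPF6, 2,6-lutidine (2 equiv), HFIP/CH2Cl2, rt
Reagents that add atoms: none
Why: Proposed new method: one-electron oxidation at the anode should take place on the tetramethoxyaryl ketone ring, and the lutidine-assisted enol(ate) oxygen on the ring-B carbonyl carbon then adds to the ring-A radical cation at C6, its only C–H carbon, after which a second electron transfer and loss of that proton rearomatize to the chromone while protons are reduced to H2 at the cathode. The closest known reaction types are anodic dehydrogenative C–H/O–H cyclizations of electron-rich arenes in HFIP (lactonization of biaryl-2-carboxylic acids) and oxidant-mediated O-cyclization of aryl ketone enols onto alkoxyarenes to give benzofurans. Ring C closes as a six-membered ortho-cyclization (6-endo-trig, O1 onto C8a with the C4a–C8a bond inside the new ring); the enol carbon cannot reach the arene without forming a four-membered ring, so only O-attack is possible. No stereocentre is formed, and the racemic methine of 15 becomes the sp2 carbon C3. The step needs ring A to react in preference to ring B and the C6–H carbon in preference to the methoxylated ortho carbon: the first rests on four donor groups against two (ring B and the benzyl group oxidize at clearly higher potential), the second on the reversibility of ipso addition, which has no proton to lose, whereas the C–H adduct aromatizes irreversibly. HFIP should stabilize the radical cation, and the charge is limited to spare the product.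

**Step 9**
Reactants: 16 2'-benzyloxy-3,5,6,7,8,4'-hexamethoxyflavone
Product: 17 5,2'-dihydroxy-3,6,7,8,4'-pentamethoxyflavone
Conditions: BCl3 (excess), pentamethylbenzene, CH2Cl2, −78 °C to 0 °C; then H2O
Reagents that add atoms: none
Why: Lewis-acid ether cleavage in which BCl3 bound to the C4 carbonyl cleaves only the peri 5-methyl ether through a six-membered chelate and ionizes the benzyl ether at low temperature, pentamethylbenzene trapping the benzyl cation by Friedel–Crafts alkylation, while the 3-methoxyl and the non-chelated aryl methyl ethers should remain.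

**Compound list**
1 | 2,3,4-trimethoxybenzaldehyde | COc1ccc(C=O)c(OC)c1OC | starting material
2 | 2,3,4-trimethoxyphenyl formate | COc1ccc(OC=O)c(OC)c1OC | intermediate
3 | 2,3,4-trimethoxyphenol | COc1ccc(O)c(OC)c1OC | intermediate
4 | 1,2,3,4-tetramethoxybenzene | COc1ccc(OC)c(OC)c1OC | intermediate
5 | methoxyacetyl chloride | COCC(=O)Cl | starting material
6 | N,O-dimethylhydroxylamine hydrochloride | CNOC.Cl | starting material
7 | N,2-dimethoxy-N-methylacetamide | COCC(=O)N(C)OC | intermediate
8 | (2,3,4,5-tetramethoxyphenyl)lithium | [Li]c1cc(OC)c(OC)c(OC)c1OC | intermediate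
9 | 2-methoxy-1-(2,3,4,5-tetramethoxyphenyl)ethan-1-one | COCC(=O)c1cc(OC)c(OC)c(OC)c1OC | intermediate
10 | 2-hydroxy-4-methoxybenzoic acid | COc1ccc(C(=O)O)c(O)c1 | starting material
11 | benzyl 2-(benzyloxy)-4-methoxybenzoate | COc1ccc(C(=O)OCc2ccccc2)c(OCc2ccccc2)c1 | intermediate
12 | 2-(benzyloxy)-4-methoxybenzoic acid | COc1ccc(C(=O)O)c(OCc2ccccc2)c1 | intermediate
13 | 2-(benzyloxy)-4-methoxybenzoyl chloride | COc1ccc(C(=O)Cl)c(OCc2ccccc2)c1 | intermediate
14 | lithium 2-methoxy-1-(2,3,4,5-tetramethoxyphenyl)ethen-1-olate (enolate geometry immaterial) | [Li]OC(=COC)c1cc(OC)c(OC)c(OC)c1OC | intermediate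
15 | 1-[2-(benzyloxy)-4-methoxyphenyl]-2-methoxy-3-(2,3,4,5-tetramethoxyphenyl)propane-1,3-dione (racemic) | COc1ccc(C(=O)C(OC)C(=O)c2cc(OC)c(OC)c(OC)c2OC)c(OCc2ccccc2)c1 | intermediate
16 | 2'-benzyloxy-3,5,6,7,8,4'-hexamethoxyflavone | COc1ccc(-c2oc3c(OC)c(OC)c(OC)c(OC)c3c(=O)c2OC)c(OCc2ccccc2)c1 | intermediate
17 | 5,2'-dihydroxy-3,6,7,8,4'-pentamethoxyflavone | COc1ccc(-c2oc3c(OC)c(OC)c(OC)c(O)c3c(=O)c2OC)c(O)c1 | target

**Step count**
Total steps: 9.
Longest linear sequence: 6 (steps 1, 2, 4, 7, 8, 9).

**Steps most likely to fail**

1. Step 8 (proposed new method). The enol oxygen may add ipso at the methoxylated ortho carbon with loss of methanol (radical-cation substitution) and so give the 5-unsubstituted chromone. The enolate may also be oxidized at carbon and dimerize or be trapped by solvent, or the electron-rich product may be oxidized further. The fallback uses known chemistry; it sets out from 4 and comes back at 16. Dibromination of 4 (Br2, CH2Cl2, 0 °C to rt) should give 1,2-dibromo-3,4,5,6-tetramethoxybenzene F1. A single bromine–magnesium exchange (i-PrMgCl·LiCl, THF, −20 °C) and acylation with Weinreb amide 7 should give 1-(2-bromo-3,4,5,6-tetramethoxyphenyl)-2-methoxyethan-1-one F2. C-aroylation of its lithium enolate with 13 under the conditions of step 7 should give 1-[2-(benzyloxy)-4-methoxyphenyl]-3-(2-bromo-3,4,5,6-tetramethoxyphenyl)-2-methoxypropane-1,3-dione F3. Intramolecular Ullmann-type O-arylation of the diketone enolate (CuI, K2CO3, DMF, 100 °C) then forms the same O1–C8a bond and delivers 16.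

2. Step 7. O-acylation of the enolate to an enol ester, or a second acylation of the product, may compete with C-acylation. The fallback sets out from 12 and 9 and comes back at 15. Acid 12 is converted (1H-benzotriazole, SOCl2, CH2Cl2, rt) into 1-[2-(benzyloxy)-4-methoxybenzoyl]-1H-benzotriazole F4. Ketone 9 is then C-acylated with it under soft enolization (MgBr2·OEt2, i-Pr2NEt, CH2Cl2, rt), where the magnesium chelate of the α-methoxy ketone should direct acylation to carbon and give 15.

3. Step 9. Over-demethylation at the 6- or 3-methoxyl, or benzylation of the liberated resorcinol-type ring B by an untrapped benzyl cation, may accompany the double unmasking. The fallback sets out from 16 and comes back at 17. Hydrogenolysis (H2, Pd/C, EtOAc/MeOH, rt) removes the benzyl group to give 2'-hydroxy-3,5,6,7,8,4'-hexamethoxyflavone F5. Chelation-controlled demethylation with anhydrous AlCl3 in MeCN at rt, followed by dilute HCl, then cleaves only the 5-methyl ether to give 17.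

**Further compounds**
F1 | step 8 | 1,2-dibromo-3,4,5,6-tetramethoxybenzene | COc1c(OC)c(OC)c(OC)c(Br)c1Br
F2 | step 8 | 1-(2-bromo-3,4,5,6-tetramethoxyphenyl)-2-methoxyethan-1-one | COCC(=O)c1c(Br)c(OC)c(OC)c(OC)c1OC
F3 | step 8 | 1-[2-(benzyloxy)-4-methoxyphenyl]-3-(2-bromo-3,4,5,6-tetramethoxyphenyl)-2-methoxypropane-1,3-dione (racemic) | COc1ccc(C(=O)C(OC)C(=O)c2c(Br)c(OC)c(OC)c(OC)c2OC)c(OCc2ccccc2)c1
F4 | step 7 | 1-[2-(benzyloxy)-4-methoxybenzoyl]-1H-benzotriazole | COc1ccc(C(=O)n2nnc3ccccc32)c(OCc2ccccc2)c1
F5 | step 9 | 2'-hydroxy-3,5,6,7,8,4'-hexamethoxyflavone | COc1ccc(-c2oc3c(OC)c(OC)c(OC)c(OC)c3c(=O)c2OC)c(O)c1
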